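**Strategy.** Everything rests on cutting the O1–C8a bond of ring C. O1 is at once the oxygen on the stereocentre C2 and an aryl ether oxygen on C8a of ring A, so ring C can be closed by a copper-catalysed intramolecular O-arylation that touches no bond at C2. In one operation this step forms the chroman ring while carrying a pre-set (S) carbinol into the ring unchanged. Its precursor is an open-chain anti 1,3-diol: the future C2 carbinol bears the 7-prenylbenzofuran-5-yl group and the future C4 carbinol bears a 2-bromo-4,6-bis(methoxymethoxy)phenyl ring. The stereocentre comes from a Noyori transfer hydrogenation of the corresponding 1,3-diketone.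

Key step: step 10

Remark on the chemistry: the carbinol that becomes C4 is oxidised in step 11, so only the (S) centre at the future C2 has to be secured. The (1S,3S) diol is drawn because the (S,S)-catalyst should deliver it; any C1 epimer formed alongside would converge on the same ketone 19.

**Route**

Step 1
Reactants: 1 3'-bromo-4'-hydroxyacetophenone
Product: 2 1-(3-bromo-4-hydroxy-5-iodophenyl)ethanone
Conditions: NIS (1.05 equiv), TsOH·H2O (10 mol%), MeCN, rt
Reagents that add atoms: N-iodosuccinimide, O=C1CCC(=O)N1I
Why: Electrophilic aromatic iodination: the phenol directs the iodonium equivalent to its only free ortho position (C5), the para position being occupied by the deactivating acetyl group.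

Step 2
Reactants: 2 1-(3-bromo-4-hydroxy-5-iodophenyl)ethanone; 3 ethynyltrimethylsilane
Product: 4 1-[3-bromo-4-hydroxy-5-(trimethylsilylethynyl)phenyl]ethanone
Conditions: Pd(PPh3)2Cl2 (2 mol%), CuI (4 mol%), Et3N, THF, rt
Reagents that add atoms: none
Why: Sonogashira coupling, chemoselective because zerovalent palladium inserts into the C–I bond at room temperature far faster than into the C–Br bond, which is kept for step 4.

Step 3
Reactants: 4 1-[3-bromo-4-hydroxy-5-(trimethylsilylethynyl)phenyl]ethanone
Product: 6 1-(7-bromobenzofuran-5-yl)ethanone, via ethynylphenol 5 (not isolated)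
Conditions: TBAF (2 equiv), THF, 65 °C
Reagents that add atoms: none
Why: Fluoride cleaves the C–Si bond and the phenoxide then adds 5-endo-dig across the terminal alkyne (TBAF-mediated cycloisomerisation of a 2-alkynylphenol), giving the 2,3-unsubstituted benzofuran.

Step 4
Reactants: 6 1-(7-bromobenzofuran-5-yl)ethanone; 7 prenylboronic acid pinacol ester
Product: 8 1-[7-(3-methylbut-2-enyl)benzofuran-5-yl]ethanone
Conditions: [1,3-bis(2,6-di(pentan-3-yl)phenyl)imidazol-2-ylidene](3-chloropyridine)PdCl2 (2 mol%), 5 M aq KOH, THF, 70 °C
Reagents that add atoms: none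
Why: Suzuki–Miyaura coupling of an allylic boronate in which the bulky N-heterocyclic carbene ligand steers C–C reductive elimination to the unsubstituted allyl terminus, so the linear prenyl (α) isomer should prevail over the 1,1-dimethylallyl (γ) isomer.

Step 5
Reactants: 9 5-bromoresorcinol
Product: 11 2-bromo-4,6-dihydroxybenzaldehyde, via iminium chloride 10 (not isolated)
Conditions: POCl3, DMF, MeCN, 0 °C to rt; then H2O, 50 °C
Reagents that add atoms: N,N-dimethylformamide, CN(C)C=O; water, O
Why: Vilsmeier–Haack formylation; as with resorcinol and orcinol the chloroiminium ion attacks C4, para to one hydroxyl and ortho to the other, rather than the doubly flanked C2, which places the formyl group next to bromine.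

Step 6
Reactants: 11 2-bromo-4,6-dihydroxybenzaldehyde
Product: 12 2-bromo-4,6-bis(methoxymethoxy)benzaldehyde
Conditions: MOMCl (3 equiv), i-Pr2NEt (4 equiv), CH2Cl2, 0 °C to rt
Reagents that add atoms: chloromethyl methyl ether, COCCl
Why: O-Alkylation of both phenols with an α-chloro ether (acetal protection), the excess of reagent overcoming the hydrogen bond between the C6 hydroxyl and the formyl group.

Step 7
Reactants: 8 1-[7-(3-methylbut-2-enyl)benzofuran-5-yl]ethanone; 12 2-bromo-4,6-bis(methoxymethoxy)benzaldehyde
Product: 14 rac-3-[2-bromo-4,6-bis(methoxymethoxy)phenyl]-3-hydroxy-1-[7-(3-methylbut-2-enyl)benzofuran-5-yl]propan-1-one, via lithium enolate 13 (not isolated)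
Conditions: LDA (1.05 equiv), THF, −78 °C; then 12, −78 °C; AcOH quench at −78 °C
Reagents that add atoms: none
Why: Directed aldol addition of a preformed lithium enolate to a non-enolisable aldehyde, chosen because a formyl group still reacts readily between two ortho substituents where a benzoate ester would resist a Claisen condensation; the new carbinol is racemic but is removed in step 8.

Step 8
Reactants: 14 rac-3-[2-bromo-4,6-bis(methoxymethoxy)phenyl]-3-hydroxy-1-[7-(3-methylbut-2-enyl)benzofuran-5-yl]propan-1-one
Product: 15 1-[2-bromo-4,6-bis(methoxymethoxy)phenyl]-3-[7-(3-methylbut-2-enyl)benzofuran-5-yl]propane-1,3-dione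
Conditions: IBX (2 equiv), EtOAc, 77 °C
Reagents that add atoms: none
Why: IBX oxidation of a β-hydroxy ketone to the β-diketone under neutral conditions that spare the MOM ethers, the prenyl alkene and the benzofuran and cannot trigger retro-aldol cleavage.

Step 9
Reactants: 15 1-[2-bromo-4,6-bis(methoxymethoxy)phenyl]-3-[7-(3-methylbut-2-enyl)benzofuran-5-yl]propane-1,3-dione
Product: 17 (1S,3S)-1-[2-bromo-4,6-bis(methoxymethoxy)phenyl]-3-[7-(3-methylbut-2-enyl)benzofuran-5-yl]propane-1,3-diol, via (3S)-hydroxy ketone 16 (not isolated)
Conditions: RuCl(p-cymene)[(S,S)-TsDPEN] (3 mol%), HCO2H/Et3N (1:1), DMF, 40 °C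
Reagents that add atoms: none
Why: Noyori asymmetric transfer hydrogenation of a 1,3-diaryl-1,3-diketone to the anti diol: the (S,S)-catalyst transfers hydride to each aryl ketone through its six-membered, CH/π-organised transition state with the facial sense that converts acetophenone into (S)-1-phenylethanol, so both carbinols should be (S), the unhindered benzofuranyl ketone reacting first.

Step 10
Reactants: 17 (1S,3S)-1-[2-bromo-4,6-bis(methoxymethoxy)phenyl]-3-[7-(3-methylbut-2-enyl)benzofuran-5-yl]propane-1,3-diol
Product: 18 (2S,4S)-5,7-bis(methoxymethoxy)-2-[7-(3-methylbut-2-enyl)benzofuran-5-yl]chroman-4-ol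
Conditions: CuI (10 mol%), 3,4,7,8-tetramethyl-1,10-phenanthroline (20 mol%), Cs2CO3 (2 equiv), toluene, 110 °C, Ar
Reagents that add atoms: none
Why: Deprotonation by Cs2CO3 lets the C3 hydroxyl bind the ligated monovalent copper as an alkoxide; oxidative addition of the ring-A C–Br bond then gives an aryl(alkoxo) complex of trivalent copper, which collapses by C–O reductive elimination to the O1–C8a bond. The closest known reaction type is the intramolecular Ullmann-type etherification of an alcohol with an aryl bromide, an established entry to chromans. Ring C closes in a 6-exo mode: the oxygen attacks the ring-A carbon and the bromide leaves outside the new ring. No stereocentre is created; C2 stays (S) because only its O–H bond is broken, and C4 is a spectator that step 11 erases. The only selectivity to be won is between the two hydroxyls, and geometry decides it: attack by the C1 oxygen would give a strained four-membered ether, whereas the C3 oxygen reaches C8a through a six-membered array. Because C4 is still an alcohol, the substrate has no enolisable β-hydroxy ketone and so cannot fragment by retro-aldol cleavage or lose water under the hot carbonate.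

Step 11
Reactants: 18 (2S,4S)-5,7-bis(methoxymethoxy)-2-[7-(3-methylbut-2-enyl)benzofuran-5-yl]chroman-4-ol
Product: 19 (2S)-5,7-bis(methoxymethoxy)-2-[7-(3-methylbut-2-enyl)benzofuran-5-yl]chroman-4-one
Conditions: DMP (1.3 equiv), NaHCO3, CH2Cl2, 0 °C to rt
Reagents that add atoms: none
Why: Dess–Martin oxidation of the benzylic C4 carbinol to the flavanone carbonyl under buffered, non-basic conditions, which removes the spectator stereocentre and leaves C2 untouched.

Step 12
Reactants: 19 (2S)-5,7-bis(methoxymethoxy)-2-[7-(3-methylbut-2-enyl)benzofuran-5-yl]chroman-4-one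
Product: 20 (2S)-5,7-dihydroxy-2-[7-(3-methylbut-2-enyl)benzofuran-5-yl]chroman-4-one (the target)
Conditions: 3 M aq HCl (cat.), MeOH, 40 °C
Reagents that add atoms: none
Why: Acid-catalysed acetal exchange with methanol removes both MOM groups as dimethoxymethane; the prenyl group has no neighbouring phenol to cyclise onto and the low temperature keeps acid-induced opening of ring C, the only path to racemisation at C2, slow.

**Compound list**

1 | 3'-bromo-4'-hydroxyacetophenone | CC(=O)c1ccc(O)c(Br)c1 | starting material
2 | 1-(3-bromo-4-hydroxy-5-iodophenyl)ethanone | CC(=O)c1cc(Br)c(O)c(I)c1 | intermediate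
3 | ethynyltrimethylsilane | C#C[Si](C)(C)C | starting material
4 | 1-[3-bromo-4-hydroxy-5-(trimethylsilylethynyl)phenyl]ethanone | CC(=O)c1cc(Br)c(O)c(C#C[Si](C)(C)C)c1 | intermediate
5 | 1-(3-bromo-5-ethynyl-4-hydroxyphenyl)ethanone (ethynylphenol) | CC(=O)c1cc(Br)c(O)c(C#C)c1 | intermediate (not isolated)
6 | 1-(7-bromobenzofuran-5-yl)ethanone | CC(=O)c1cc(Br)c2occc2c1 | intermediate
7 | prenylboronic acid pinacol ester (4,4,5,5-tetramethyl-2-(3-methylbut-2-enyl)-1,3,2-dioxaborolane) | CC(C)=CCB1OC(C)(C)C(C)(C)O1 | starting material
8 | 1-[7-(3-methylbut-2-enyl)benzofuran-5-yl]ethanone | CC(=O)c1cc(CC=C(C)C)c2occc2c1 | intermediate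
9 | 5-bromoresorcinol | Oc1cc(O)cc(Br)c1 | starting material
10 | N-(2-bromo-4,6-dihydroxybenzylidene)-N-methylmethanaminium chloride (iminium chloride) | C[N+](C)=Cc1c(O)cc(O)cc1Br.[Cl-] | intermediate (not isolated)
11 | 2-bromo-4,6-dihydroxybenzaldehyde | O=Cc1c(O)cc(O)cc1Br | intermediate
12 | 2-bromo-4,6-bis(methoxymethoxy)benzaldehyde | COCOc1cc(Br)c(C=O)c(OCOC)c1 | intermediate
13 | lithium 1-[7-(3-methylbut-2-enyl)benzofuran-5-yl]ethenolate (lithium enolate) | C=C(O[Li])c1cc(CC=C(C)C)c2occc2c1 | intermediate (not isolated)
14 | rac-3-[2-bromo-4,6-bis(methoxymethoxy)phenyl]-3-hydroxy-1-[7-(3-methylbut-2-enyl)benzofuran-5-yl]propan-1-one | CC(C)=CCc1cc(C(=O)CC(O)c3c(Br)cc(OCOC)cc3OCOC)cc2ccoc12 | intermediate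
15 | 1-[2-bromo-4,6-bis(methoxymethoxy)phenyl]-3-[7-(3-methylbut-2-enyl)benzofuran-5-yl]propane-1,3-dione | CC(C)=CCc1cc(C(=O)CC(=O)c3c(Br)cc(OCOC)cc3OCOC)cc2ccoc12 | intermediate
16 | (3S)-1-[2-bromo-4,6-bis(methoxymethoxy)phenyl]-3-hydroxy-3-[7-(3-methylbut-2-enyl)benzofuran-5-yl]propan-1-one | CC(C)=CCc1cc([C@@H](O)CC(=O)c3c(Br)cc(OCOC)cc3OCOC)cc2ccoc12 | intermediate (not isolated)
17 | (1S,3S)-1-[2-bromo-4,6-bis(methoxymethoxy)phenyl]-3-[7-(3-methylbut-2-enyl)benzofuran-5-yl]propane-1,3-diol | CC(C)=CCc1cc([C@@H](O)C[C@H](O)c3c(Br)cc(OCOC)cc3OCOC)cc2ccoc12 | intermediate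
18 | (2S,4S)-5,7-bis(methoxymethoxy)-2-[7-(3-methylbut-2-enyl)benzofuran-5-yl]chroman-4-ol | CC(C)=CCc1cc([C@@H]2C[C@H](O)c3c(OCOC)cc(OCOC)cc3O2)cc2ccoc12 | intermediate
19 | (2S)-5,7-bis(methoxymethoxy)-2-[7-(3-methylbut-2-enyl)benzofuran-5-yl]chroman-4-one | CC(C)=CCc1cc([C@@H]2CC(=O)c3c(OCOC)cc(OCOC)cc3O2)cc2ccoc12 | intermediate
20 | (2S)-5,7-dihydroxy-2-[7-(3-methylbut-2-enyl)benzofuran-5-yl]chroman-4-one | CC(C)=CCc1cc([C@@H]2CC(=O)c3c(O)cc(O)cc3O2)cc2ccoc12 | target

**Step count.** Total: 12 steps. Longest linear sequence: 10 steps (steps 1–4 and 7–12); steps 5–6 form the ring-A branch.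

**Steps most likely to fail**

Step 10. Oxidative addition may stall, or the copper may be held unproductively by the 1,3-diol, so that reductive loss of bromine by hydride transfer from an alkoxide overtakes C–O bond formation. The fallback changes the metal and the mechanism: from 17, Pd(OAc)2 (3 mol%) with racemic 2-(di-tert-butylphosphino)-1,1'-binaphthyl (4 mol%) and Cs2CO3 in toluene at 80 °C. Here zerovalent palladium inserts into the C–Br bond and the bulky phosphine forces C–O reductive elimination ahead of β-hydride elimination. The route is rejoined at 18, and no new compound is made (entry F0 below).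

Step 9. The second hydride transfer, to the carbonyl flanked by bromine and an OMOM group, may be too slow, so that the reduction stops after the first carbonyl. The fallback replaces catalyst control by substrate direction: the hydroxy ketone 16 is isolated and reduced with Me4NBH(OAc)3 in MeCN/AcOH at −20 °C (Evans–Saksena reduction). The (3S) hydroxyl binds boron and delivers hydride internally to give the anti diol, which rejoins the route at 17. No new compound is made (entry F0 below).

Step 4. The allyl unit may transpose during C–C bond formation, giving the branched 1,1-dimethylallyl isomer, or the methyl ketone may self-condense under aqueous KOH. The fallback builds the prenyl group in two stages without an unsymmetrical allyl–metal species. From 6, Stille coupling with allyltributylstannane (Pd(PPh3)4, toluene, 100 °C) should give 1-(7-allylbenzofuran-5-yl)ethanone F1. Cross-metathesis of F1 with excess 2-methyl-2-butene (second-generation Grubbs catalyst, CH2Cl2, 40 °C) then turns allyl into prenyl and rejoins the route at 8.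

**Further compounds**

F1 | step 4 | 1-(7-allylbenzofuran-5-yl)ethanone | CC(=O)c1cc(CC=C)c2occc2c1
F0 | step 9 | none | none
F0 | step 10 | none | none
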